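**Plan**

1. Retrosynthesis, first cut: after removal of five acetates, the dihydrofuran O1–C2 bond is cut. The ring O1–C2–C3–C3a–C7a is the Cloke–Wilson isomer of a spirocyclopropane C2–C3–C3a, because C3a is the central carbon of the fused pyran-2,4-dione (C4 lactone C=O and C7a ketone C=O as geminal acceptors) and C2 carries an aryl donor.
2. Second cut: the cyclopropane bonds C3a–C2 and C3a–C3, giving a 3-diazo-6-arylpyran-2,4-dione (carbene source) and (Z)-hispidin triacetate (alkene).
3. Third cut: each 4-hydroxy-2-pyranone into a methyl ketone and malonyl dichloride.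
4. Forward order: two pyranone annulations; diazo transfer on one, O-acetylation and E→Z photoisomerisation on the other; Rh-carbene cyclopropanation; ring expansion 3→5 that closes the furo[3,2-c]pyranone; global deacetylation.
5. Stereochemistry: the 2,3-cis relation comes from the Z-alkene (stereospecific cyclopropanation) and should pass through the ring expansion with net retention (two SN2 inversions at C2); the absolute configuration comes from the chiral Rh(II) carboxylate.
6. Helpers: the acetates protect all OH groups and weaken the aryl donor, so that the cyclopropane can be isolated and C2 does not ionise; they come off in the last step.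

Key step: step 9

Assumption: the target SMILES is read as the 2,3-cis (2R,3S) dihydrofuran, and the antipode of the Rh(II) catalyst in step 8 is taken to be whichever gives the (1R,2R)-cyclopropane in a test reaction, since its sense of induction cannot be predicted for this carbene/alkene pair.

**Route**

Step 1
Reactants: 1 3',4'-dihydroxyacetophenone
Product: 2 4-acetyl-1,2-phenylene diacetate
Conditions: Ac2O, pyridine, CH2Cl2, 0 °C → rt
Reagents that add atoms: acetic anhydride, CC(=O)OC(C)=O
Why: Standard pyridine-mediated O-acetylation of a catechol; the acetates protect the phenols and lower the donor strength of the aryl ring for steps 8 and 9.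

Step 2
Reactants: 2 4-acetyl-1,2-phenylene diacetate; 3 malonyl dichloride
Product: 5 4-(4-hydroxy-2-oxo-2H-pyran-6-yl)-1,2-phenylene diacetate, via silyl enol ether 4 (not isolated)
Conditions: TMSOTf, Et3N, CH2Cl2, 0 °C; pentane filtration; then 3, Et2O, −78 °C → rt
Reagents that add atoms: none
Why: Soft enolisation gives the silyl enol ether, which is C-acylated by malonyl dichloride and lactonises through the aryl ketone enol oxygen (malonyl dichloride annulation of silyl enol ethers to 4-hydroxy-2-pyranones); no strong base is present, so the aryl acetates should survive.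

Step 3
Reactants: 5 4-(4-hydroxy-2-oxo-2H-pyran-6-yl)-1,2-phenylene diacetate
Product: 6 4-(3-diazo-2,4-dioxo-3,4-dihydro-2H-pyran-6-yl)-1,2-phenylene diacetate
Conditions: p-ABSA, Et3N, MeCN, 0 °C → rt
Reagents that add atoms: 4-acetamidobenzenesulfonyl azide (p-ABSA), CC(=O)Nc1ccc(cc1)S(=O)(=O)N=[N+]=[N-]
Why: Regitz diazo transfer to the acidic C3 position of the cyclic 1,3-dicarbonyl system, as known for 4-hydroxy-2-pyranones and 4-hydroxycoumarins.

Step 4
Reactants: 7 (E)-4-(3,4-dihydroxyphenyl)but-3-en-2-one
Product: 8 4-[(E)-3-oxobut-1-enyl]-1,2-phenylene diacetate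
Conditions: Ac2O, pyridine, CH2Cl2, 0 °C → rt
Reagents that add atoms: acetic anhydride, CC(=O)OC(C)=O
Why: Standard O-acetylation of the catechol, for the same reasons as in step 1.

Step 5
Reactants: 8 4-[(E)-3-oxobut-1-enyl]-1,2-phenylene diacetate; 3 malonyl dichloride
Product: 10 4-[(E)-2-(4-hydroxy-2-oxo-2H-pyran-6-yl)ethenyl]-1,2-phenylene diacetate, via silyl dienol ether 9 (not isolated)
Conditions: TMSOTf, Et3N, CH2Cl2, 0 °C; pentane filtration; then 3, Et2O, −78 °C → rt
Reagents that add atoms: none
Why: The methyl ketone enolises on the methyl side to the cross-conjugated 2-silyloxydiene, which is acylated at its terminal CH2 and lactonises as in step 2 (same pyranone annulation); the (E)-styryl double bond takes no part.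

Step 6
Reactants: 10 4-[(E)-2-(4-hydroxy-2-oxo-2H-pyran-6-yl)ethenyl]-1,2-phenylene diacetate
Product: 11 4-[(E)-2-(4-acetoxy-2-oxo-2H-pyran-6-yl)ethenyl]-1,2-phenylene diacetate (hispidin triacetate)
Conditions: Ac2O, pyridine, CH2Cl2, 0 °C
Reagents that add atoms: acetic anhydride, CC(=O)OC(C)=O
Why: O-acetylation of the vinylogous acid (known for 4-hydroxy-2-pyranones), which masks the acidic OH against O–H insertion in step 8; DMAP and heat are avoided to prevent O→C acyl migration.

Step 7
Reactants: 11 hispidin triacetate (E)
Product: 12 4-[(Z)-2-(4-acetoxy-2-oxo-2H-pyran-6-yl)ethenyl]-1,2-phenylene diacetate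
Conditions: fac-Ir(ppy)3 (1 mol %), degassed MeCN (0.01 M), 450 nm LED, rt, dark work-up; E isomer recycled
Reagents that add atoms: none
Why: Sensitised contra-thermodynamic E→Z isomerisation of a styrenyl chromophore by triplet energy transfer; the Z isomer should accumulate because its twisted, less conjugated π-system is the poorer energy acceptor, and high dilution suppresses [2+2] dimerisation.

Step 8
Reactants: 12 (Z)-hispidin triacetate; 6 4-(3-diazo-2,4-dioxo-3,4-dihydro-2H-pyran-6-yl)-1,2-phenylene diacetate
Product: 13 (1R,2R)-2-(4-acetoxy-2-oxo-2H-pyran-6-yl)-1,6-bis(3,4-diacetoxyphenyl)-5-oxaspiro[2.5]oct-6-ene-4,8-dione (aryl at C1 cis to pyranonyl at C2; both epimers at spiro C3)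
Conditions: Rh2(S-NTTL)4 (2 mol %), 6 (2 equiv, slow addition), PhCF3, 25 → 40 °C; rapid filtration over deactivated silica
Reagents that add atoms: none
Why: Rh(II)-catalysed carbene transfer from the 2-diazo-1,3-dicarbonyl compound to the alkene (metal-carbene cyclopropanation) is concerted and therefore stereospecific, so the Z geometry of 12 fixes the cis relation of C1 and C2, while the chiral carboxylate ligands select the alkene face and set both centres as R; the spiro carbon forms as a mixture that does not matter because it becomes sp2 in step 9.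

Step 9
Reactants: 13 cis-(1R,2R)-spirocyclopropane
Product: 15 (2R,3S)-3-(4-acetoxy-2-oxo-2H-pyran-6-yl)-2,6-bis(3,4-diacetoxyphenyl)-2,3-dihydro-4H-furo[3,2-c]pyran-4-one, via benzylic iodide magnesium enolate 14 (not isolated)
Conditions: MgI2 (10 mol %), THF/CH2Cl2, −20 → 0 °C, dark, Ar; quenched at full conversion
Reagents that add atoms: none
Why: Mg2+ chelates the two carbonyl oxygens of the spiro pyran-2,4-dione and iodide opens the polarised C3–C1 bond by SN2 attack at the benzylic carbon C1 with inversion to give 14, whose enolate oxygen from the former C8 ketone then displaces iodide with a second inversion, so that the cyclopropane strain is released and iodide is returned. The closest known reaction type is the halide- or Lewis acid-catalysed Cloke–Wilson rearrangement of aryl-substituted spirocyclopropanes of cyclic 1,3-diones to 2-aryl-2,3-dihydrofurans. The five-membered ring closes by a 5-exo-tet O-alkylation. No new stereocentre is created: C2 of the product (R) is C1 of 13 transferred with net retention by the double inversion, and C3 (S) is C2 of 13 and is not touched, so the cis relation set by the Z-alkene is carried over. Three selectivities are needed: cleavage of C3–C1 and not C3–C2, secured because only C1 bears an aryl group that stabilises the loose SN2 transition state while the pyranonyl at C2 is an acceptor; closure through the ketone oxygen and not the lactone carbonyl oxygen, secured because only the former gives the more stable 4-alkoxy-2-pyranone and the other adduct can be re-opened by iodide; and substitution over ionisation at C2, secured by the acetoxy groups, which make the aryl ring a poor cation stabiliser. Low iodide loading and low temperature are chosen to keep iodide–iodide exchange at C2 slower than ring closure.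

Step 10
Reactants: 15 pentaacetate of the target
Product: 16 (2R,3S)-2,6-bis(3,4-dihydroxyphenyl)-3-(4-hydroxy-2-oxo-2H-pyran-6-yl)-2,3-dihydro-4H-furo[3,2-c]pyran-4-one (CNP0224684.1)
Conditions: N2H4·AcOH (8 equiv), AcOH (2 equiv), DMF, 0 °C, Ar; work-up at pH about 5
Reagents that add atoms: none
Why: Hydrazinolysis of the four aryl acetates and the enol acetate (aminolysis of activated esters) under weakly acidic buffering, which keeps the liberated para-phenol protonated so that the benzylic C2–O bond should not open through a quinone methide and C2 and C3 stay as set.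

**Compound list**

1 | 3',4'-dihydroxyacetophenone | CC(=O)c1ccc(O)c(O)c1 | starting material
2 | 4-acetyl-1,2-phenylene diacetate | CC(=O)Oc1ccc(C(C)=O)cc1OC(C)=O | intermediate
3 | malonyl dichloride | O=C(Cl)CC(=O)Cl | starting material
4 | 4-[1-(trimethylsilyloxy)ethenyl]-1,2-phenylene diacetate (silyl enol ether, not isolated) | C=C(O[Si](C)(C)C)c1ccc(OC(C)=O)c(OC(C)=O)c1 | intermediate
5 | 4-(4-hydroxy-2-oxo-2H-pyran-6-yl)-1,2-phenylene diacetate | CC(=O)Oc1ccc(-c2cc(O)cc(=O)o2)cc1OC(C)=O | intermediate
6 | 4-(3-diazo-2,4-dioxo-3,4-dihydro-2H-pyran-6-yl)-1,2-phenylene diacetate | CC(=O)Oc1ccc(C2=CC(=O)C(=[N+]=[N-])C(=O)O2)cc1OC(C)=O | intermediate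
7 | (E)-4-(3,4-dihydroxyphenyl)but-3-en-2-one | CC(=O)/C=C/c1ccc(O)c(O)c1 | starting material
8 | 4-[(E)-3-oxobut-1-enyl]-1,2-phenylene diacetate | CC(=O)/C=C/c1ccc(OC(C)=O)c(OC(C)=O)c1 | intermediate
9 | 4-[(E)-3-(trimethylsilyloxy)buta-1,3-dienyl]-1,2-phenylene diacetate (silyl dienol ether, not isolated) | C=C(O[Si](C)(C)C)/C=C/c1ccc(OC(C)=O)c(OC(C)=O)c1 | intermediate
10 | 4-[(E)-2-(4-hydroxy-2-oxo-2H-pyran-6-yl)ethenyl]-1,2-phenylene diacetate | CC(=O)Oc1ccc(/C=C/c2cc(O)cc(=O)o2)cc1OC(C)=O | intermediate
11 | 4-[(E)-2-(4-acetoxy-2-oxo-2H-pyran-6-yl)ethenyl]-1,2-phenylene diacetate (hispidin triacetate) | CC(=O)Oc1ccc(/C=C/c2cc(OC(C)=O)cc(=O)o2)cc1OC(C)=O | intermediate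
12 | 4-[(Z)-2-(4-acetoxy-2-oxo-2H-pyran-6-yl)ethenyl]-1,2-phenylene diacetate | CC(=O)Oc1ccc(/C=C\c2cc(OC(C)=O)cc(=O)o2)cc1OC(C)=O | intermediate
13 | (1R,2R)-2-(4-acetoxy-2-oxo-2H-pyran-6-yl)-1,6-bis(3,4-diacetoxyphenyl)-5-oxaspiro[2.5]oct-6-ene-4,8-dione, C1-aryl and C2-pyranonyl cis, both epimers at spiro C3 | CC(=O)Oc1cc([C@@H]2[C@H](c3ccc(OC(C)=O)c(OC(C)=O)c3)C24C(=O)C=C(c5ccc(OC(C)=O)c(OC(C)=O)c5)OC4=O)oc(=O)c1 | intermediate
14 | iodomagnesium enolate of 3-[(1R,2S)-1-(4-acetoxy-2-oxo-2H-pyran-6-yl)-2-(3,4-diacetoxyphenyl)-2-iodoethyl]-6-(3,4-diacetoxyphenyl)-4-hydroxy-2H-pyran-2-one (not isolated) | CC(=O)Oc1cc([C@@H](C2=C(O[Mg]I)C=C(c3ccc(OC(C)=O)c(OC(C)=O)c3)OC2=O)[C@H](I)c2ccc(OC(C)=O)c(OC(C)=O)c2)oc(=O)c1 | intermediate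
15 | (2R,3S)-3-(4-acetoxy-2-oxo-2H-pyran-6-yl)-2,6-bis(3,4-diacetoxyphenyl)-2,3-dihydro-4H-furo[3,2-c]pyran-4-one (2,3-cis) | CC(=O)Oc1cc([C@H]2c3c(cc(-c4ccc(OC(C)=O)c(OC(C)=O)c4)oc3=O)O[C@H]2c2ccc(OC(C)=O)c(OC(C)=O)c2)oc(=O)c1 | intermediate
16 | (2R,3S)-2,6-bis(3,4-dihydroxyphenyl)-3-(4-hydroxy-2-oxo-2H-pyran-6-yl)-2,3-dihydro-4H-furo[3,2-c]pyran-4-one (2,3-cis) | O=c1cc(O)cc([C@H]2c3c(cc(-c4ccc(O)c(O)c4)oc3=O)O[C@H]2c2ccc(O)c(O)c2)o1 | target

**Step count**

Total steps: 10. Longest linear sequence: 7 (steps 4 to 10, from 7).

**Steps most likely to fail**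

Step 8. Carbene transfer to a hindered 1,2-disubstituted alkene may be slower than carbene dimerisation or Wolff rearrangement. The facial selectivity of the chiral catalyst may be poor. The cyclopropane may also open in the flask to a zwitterion and lose the cis geometry. The fallback sets out from 5 and 12 and comes back to the route at 13. Compound 5 would be converted with PhI(OAc)2 (CH2Cl2, 0 °C) into the phenyliodonium ylide of 5, F1. F1 would transfer the same carbene to 12 at 0 °C under the robust achiral catalyst Rh2(esp)2, which should give the cis-cyclopropane as a racemate, that is 13 together with its (1S,2S) enantiomer, F2. Preparative chiral SFC would then deliver 13, so that the absolute configuration comes from resolution and not from catalyst control.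

Step 9. Ionisation or iodide–iodide exchange at C2 may erode the cis relation toward the more stable trans isomer. Iodide may also attack the pyranonyl-bearing cyclopropane carbon, or the lactone oxygen may close the ring. The fallback sets out from 13 and comes back at 15, and runs the two inversions as separate, checked operations without free iodide. Anhydrous HBr (1 equiv, from TMSBr and MeOH, CH2Cl2, −40 °C) should add across the C3–C1 bond with inversion at the benzylic carbon. The product, isolated as its free enol, is 3-[(1R,2S)-1-(4-acetoxy-2-oxo-2H-pyran-6-yl)-2-bromo-2-(3,4-diacetoxyphenyl)ethyl]-6-(3,4-diacetoxyphenyl)-4-hydroxy-2H-pyran-2-one, F3. Solid NaHCO3 in acetone at 0 °C should then close the ring by intramolecular SN2 O-alkylation (second inversion) to 15, and the bromide leaves the solution as insoluble NaBr.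

Step 10. The benzylic C2–O bond may open reversibly (quinone methide from the free para-phenol, or benzylic cation) and re-close to the trans isomer. Hydrazine may also attack the lactone or vinylogous ester carbons of the pyranones. The fallback sets out from 15 and comes back at 16. It replaces aminolysis in solution by biocatalytic alcoholysis: immobilised Candida antarctica lipase B, n-BuOH, MTBE/THF, 30 °C, under argon. No base or free nitrogen nucleophile is present, and aryl and enol acetates are good acyl donors for this enzyme.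

**Further compounds**

F1 | step 8 | phenyliodonium ylide of 5: 6-(3,4-diacetoxyphenyl)-2-oxo-3-(phenyliodonio)-2H-pyran-4-olate | O=C1OC(c2ccc(OC(C)=O)c(OC(C)=O)c2)=CC([O-])=C1[I+]c1ccccc1
F2 | step 8 | (1S,2S) enantiomer of 13 | CC(=O)Oc1cc([C@H]2[C@@H](c3ccc(OC(C)=O)c(OC(C)=O)c3)C24C(=O)C=C(c5ccc(OC(C)=O)c(OC(C)=O)c5)OC4=O)oc(=O)c1
F3 | step 9 | 3-[(1R,2S)-1-(4-acetoxy-2-oxo-2H-pyran-6-yl)-2-bromo-2-(3,4-diacetoxyphenyl)ethyl]-6-(3,4-diacetoxyphenyl)-4-hydroxy-2H-pyran-2-one | CC(=O)Oc1cc([C@@H](c2c(O)cc(-c3ccc(OC(C)=O)c(OC(C)=O)c3)oc2=O)[C@H](Br)c2ccc(OC(C)=O)c(OC(C)=O)c2)oc(=O)c1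
F0 | step 10 | none | none
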